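**Plan**
- Retrosynthetic cuts, in order: the three benzyl ethers of unit 2; the C4a–C5 bond of ring A of unit 1; C7–C6 and then C8–C7 of the side arm; the biaryl bond C3'–C8''; finally the pyranone (to an aryl ester and acetylacetone) and the flavone of unit 2 (to an acetophenone and an aldehyde).
- Enabling feature: ring A of unit 1 is a phloroglucinol ring with oxygen on C5, C7 and C8a and hydrogen on C6 and C8. C8–C7–C6–C5 can therefore be carried as a CH2–CO–CH2–CO2Me arm on a 2-aryl-4-pyranone whose ring already holds O1, C2, C3, C4, C4a and C8a.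
- Forward order: ring C of unit 2 closes first (8-iodoflavone). The 4-pyranone, the future ring C of unit 1, is made separately from a triketone. The two halves are joined by Suzuki coupling, the methyl group is grown into the keto ester, and ring A of unit 1 closes last, before debenzylation.
- Stereochemistry: the target has no stereocentre and no stereogenic double bond; the E geometry of the chalcone disappears on cyclization.

Key step: step 11

Remark: unit 1 is the flavone carrying the dimethoxyphenyl ring B (primed locants), unit 2 the apigenin half (double-primed locants). The target SMILES defines no configuration for the hindered C3'–C8'' axis, so no atroposelective step is planned. Mg(OMe)2 and Mg(O2CCH2CO2Me)2 are taken as purchased reagents.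

Step 1
Reactants: 1 2,4,6-trihydroxyacetophenone
Product: 2 1-[2,4-bis(benzyloxy)-6-hydroxyphenyl]ethan-1-one
Conditions: BnBr (2.1 equiv), K2CO3 (2.2 equiv), DMF, 0 °C to rt
Reagents that add atoms: benzyl bromide, BrCc1ccccc1
Why: Williamson ether synthesis, in which the para hydroxyl and one ortho hydroxyl are alkylated while the remaining ortho hydroxyl, hydrogen-bonded to the acetyl group, is the least nucleophilic and should stay free.

Step 2
Reactants: 2 1-[2,4-bis(benzyloxy)-6-hydroxyphenyl]ethan-1-one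
Product: 3 1-[4,6-bis(benzyloxy)-2-hydroxy-3-iodophenyl]ethan-1-one
Conditions: BnMe3N+ ICl2− (1.05 equiv), NaHCO3, CH2Cl2/MeOH, rt
Reagents that add atoms: benzyltrimethylammonium dichloroiodate, C[N+](C)(C)Cc1ccccc1.Cl[I-]Cl
Why: Electrophilic aromatic iodination with this mild reagent is expected ortho to the free phenol, as known for 2-hydroxy-4,6-dialkoxyacetophenones, and that carbon becomes C8'' of the flavone.

Step 3
Reactants: 3 1-[4,6-bis(benzyloxy)-2-hydroxy-3-iodophenyl]ethan-1-one; 4 4-(benzyloxy)benzaldehyde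
Product: 5 (E)-1-[4,6-bis(benzyloxy)-2-hydroxy-3-iodophenyl]-3-[4-(benzyloxy)phenyl]prop-2-en-1-one
Conditions: KOH (50% aq.), EtOH/THF, rt
Reagents that add atoms: none
Why: Claisen–Schmidt aldol condensation of the methyl ketone enolate with a non-enolizable aldehyde should give the E-enone after loss of water.

Step 4
Reactants: 5 (E)-1-[4,6-bis(benzyloxy)-2-hydroxy-3-iodophenyl]-3-[4-(benzyloxy)phenyl]prop-2-en-1-one
Product: 6 5,7-bis(benzyloxy)-2-[4-(benzyloxy)phenyl]-8-iodo-4H-chromen-4-one (8-iodo-5,7,4'-tri-O-benzylapigenin)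
Conditions: I2 (10 mol %), DMSO, 130 °C
Reagents that add atoms: none
Why: Iodine-catalysed oxidative cyclization of a 2'-hydroxychalcone in DMSO (conjugate addition of the phenol, then dehydrogenation with DMSO as terminal oxidant) is the standard flavone synthesis and is compatible with aryl iodides and benzyl ethers.

Step 5
Reactants: 7 methyl 3-bromo-4,5-dimethoxybenzoate; 8 acetylacetone
Product: 9 1-(3-bromo-4,5-dimethoxyphenyl)hexane-1,3,5-trione
Conditions: 8 (3 equiv), LiN(iPr)2 (6 equiv), THF, −78 to 0 °C; then 7, 0 °C to rt; 1 M HCl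
Reagents that add atoms: none
Why: The dianion of a 1,3-diketone is acylated by esters at its terminal carbon (Claisen-type acylation), and the excess dianion absorbs the acidic triketone, while no free amide base remains to attack the aryl bromide.

Step 6
Reactants: 9 1-(3-bromo-4,5-dimethoxyphenyl)hexane-1,3,5-trione
Product: 10 2-(3-bromo-4,5-dimethoxyphenyl)-6-methyl-4H-pyran-4-one
Conditions: conc. H2SO4, 0 °C, short contact; ice
Reagents that add atoms: none
Why: Acid-catalysed cyclodehydration of a 1,3,5-triketone (enol oxygen onto the distal carbonyl, loss of water) is the classical entry to 2,6-disubstituted 4-pyranones.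

Step 7
Reactants: 10 2-(3-bromo-4,5-dimethoxyphenyl)-6-methyl-4H-pyran-4-one
Product: 11 2-[3,4-dimethoxy-5-(4,4,5,5-tetramethyl-1,3,2-dioxaborolan-2-yl)phenyl]-6-methyl-4H-pyran-4-one
Conditions: B2pin2 (1.2 equiv), PdCl2(dppf) (5 mol %), KOAc (3 equiv), 1,4-dioxane, 90 °C
Reagents that add atoms: bis(pinacolato)diboron, CC1(C)OB(OC1(C)C)B1OC(C)(C)C(C)(C)O1
Why: Miyaura borylation of an aryl bromide uses only the weak base KOAc, which should leave the pyranone and its acidic methyl group untouched.

Step 8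
Reactants: 6 8-iodo-5,7,4'-tri-O-benzylapigenin; 11 2-[3,4-dimethoxy-5-(4,4,5,5-tetramethyl-1,3,2-dioxaborolan-2-yl)phenyl]-6-methyl-4H-pyran-4-one
Product: 12 5,7-bis(benzyloxy)-2-[4-(benzyloxy)phenyl]-8-[2,3-dimethoxy-5-(6-methyl-4-oxo-4H-pyran-2-yl)phenyl]-4H-chromen-4-one
Conditions: Pd(OAc)2 (5 mol %), SPhos (10 mol %), K3PO4 (3 equiv), toluene/H2O, 90 °C
Reagents that add atoms: none
Why: Suzuki–Miyaura coupling with the bulky, electron-rich biarylphosphine SPhos is suited to a tri-ortho-substituted biaryl, and the more hindered partner is placed as the iodide as in known 8-arylflavone couplings.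

Step 9
Reactants: 12 5,7-bis(benzyloxy)-2-[4-(benzyloxy)phenyl]-8-[2,3-dimethoxy-5-(6-methyl-4-oxo-4H-pyran-2-yl)phenyl]-4H-chromen-4-one
Product: 13 2-{6-[3-(5'',7'',4'''-tri-O-benzylapigenin-8''-yl)-4,5-dimethoxyphenyl]-4-oxo-4H-pyran-2-yl}acetic acid
Conditions: LiN(SiMe3)2 (1.2 equiv), THF, −78 °C; CO2, −78 to −20 °C; cold 1 M HCl; used without heating
Reagents that add atoms: carbon dioxide, O=C=O
Why: The 6-methyl group of a 4-pyranone is a vinylogous methyl ketone, so LiN(SiMe3)2 should remove one of its protons without touching the ring CH positions of the pyranone or flavone, and the extended enolate is carboxylated at the exocyclic carbon (lateral metalation and carboxylation).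

Step 10
Reactants: 13 2-{6-[3-(5'',7'',4'''-tri-O-benzylapigenin-8''-yl)-4,5-dimethoxyphenyl]-4-oxo-4H-pyran-2-yl}acetic acid
Product: 15 methyl 4-{6-[3-(5'',7'',4'''-tri-O-benzylapigenin-8''-yl)-4,5-dimethoxyphenyl]-4-oxo-4H-pyran-2-yl}-3-oxobutanoate, via acyl imidazolide 14 (not isolated)
Conditions: 1,1'-carbonyldiimidazole (1.2 equiv), THF, rt; then Mg(O2CCH2CO2Me)2 (1.5 equiv), THF, rt to 40 °C; 1 M HCl
Reagents that add atoms: magnesium bis(methyl malonate), [Mg+2].COC(=O)CC(=O)[O-].COC(=O)CC(=O)[O-]; 1,1'-carbonyldiimidazole, O=C(n1ccnc1)n1ccnc1 (its imidazole is carried only in 14)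
Why: Masamune homologation, in which the acyl imidazolide C-acylates the magnesium enolate of the malonate half ester and loss of CO2 gives the beta-keto ester under nearly neutral conditions that the benzyl ethers and both pyranone rings tolerate.

Step 11
Reactants: 15 methyl 4-{6-[3-(5'',7'',4'''-tri-O-benzylapigenin-8''-yl)-4,5-dimethoxyphenyl]-4-oxo-4H-pyran-2-yl}-3-oxobutanoate
Product: 16 5'',7'',4'''-tri-O-benzyl-5'-methoxybilobetin
Conditions: Mg(OMe)2 (5 equiv), MeOH/THF, 60 °C; then 2 M HCl, 40 °C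
Reagents that add atoms: none
Why: Proposed new method: in methanol the anions of 15 interconvert, and the one deprotonated at C8 (the CH2 between pyranone and ketone) is a dienolate O4–C4=C4a–C8a=C8 whose magnesium ion on O4 can bind the ester carbonyl and deliver it to C4a (pyranone C5); C-acylation there, loss of methoxide and two enolizations should give the aromatic 5,7-dihydroxy ring A with ring C untouched. The closest known reaction is the base-mediated Claisen (Dieckmann-type) cyclization of 3,5,7-triketo esters to acylphloroglucinols, where a beta-keto ester terminus is likewise the acyl donor; what has not been shown is a ring carbon of an intact 4-pyranone, the enol-ether-locked form of that triketone, acting as the nucleophile. Ring A closes in a 6-(enolexo)-exo-trig mode and no stereocentre is created. The step needs C-acylation at C4a to win over aldol attack of C6 on the C4 carbonyl, over O-acylation and over reaction at C8, and the intact pyranone secures this because C6 could reach C4 only through a bridged ring with bridgehead double bonds, C8 only through a four-membered ring and the enolate oxygens only through four- or eight-membered rings. If methoxide opens the pyranone instead, the open pentaketide can fold in the same Claisen sense to a 2,4,6-trihydroxyphenyl 1,3-diketone that the acidic work-up recloses to the same flavone, ring A being symmetric about the C4a–C7 axis. Aromatization and the stable magnesium chelate of the 5-hydroxy-4-ketone should make the closure irreversible.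

Step 12
Reactants: 16 5'',7'',4'''-tri-O-benzyl-5'-methoxybilobetin
Product: 17 5'-methoxybilobetin
Conditions: BCl3 (10 equiv), C6HMe5 (12 equiv), CH2Cl2, −78 to −40 °C; MeOH, then aq. HCl
Reagents that add atoms: none
Why: BCl3 cleaves aryl benzyl ethers at low temperature while pentamethylbenzene traps the benzyl cation (Friedel–Crafts scavenging), so the two aryl methyl ethers and the electron-rich phloroglucinol rings should be left alone.

**Compound list**
1 | 2,4,6-trihydroxyacetophenone | CC(=O)c1c(O)cc(O)cc1O | starting material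
2 | 1-[2,4-bis(benzyloxy)-6-hydroxyphenyl]ethan-1-one | CC(=O)c1c(O)cc(OCc2ccccc2)cc1OCc1ccccc1 | intermediate
3 | 1-[4,6-bis(benzyloxy)-2-hydroxy-3-iodophenyl]ethan-1-one | CC(=O)c1c(O)c(I)c(OCc2ccccc2)cc1OCc1ccccc1 | intermediate
4 | 4-(benzyloxy)benzaldehyde | O=Cc1ccc(OCc2ccccc2)cc1 | starting material
5 | (E)-1-[4,6-bis(benzyloxy)-2-hydroxy-3-iodophenyl]-3-[4-(benzyloxy)phenyl]prop-2-en-1-one | O=C(/C=C/c1ccc(OCc2ccccc2)cc1)c1c(O)c(I)c(OCc2ccccc2)cc1OCc1ccccc1 | intermediate
6 | 5,7-bis(benzyloxy)-2-[4-(benzyloxy)phenyl]-8-iodo-4H-chromen-4-one | Ic1c(OCc2ccccc2)cc(OCc2ccccc2)c2c(=O)cc(-c3ccc(OCc4ccccc4)cc3)oc12 | intermediate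
7 | methyl 3-bromo-4,5-dimethoxybenzoate | COC(=O)c1cc(Br)c(OC)c(OC)c1 | starting material
8 | acetylacetone (pentane-2,4-dione) | CC(=O)CC(C)=O | starting material
9 | 1-(3-bromo-4,5-dimethoxyphenyl)hexane-1,3,5-trione | COc1cc(C(=O)CC(=O)CC(C)=O)cc(Br)c1OC | intermediate
10 | 2-(3-bromo-4,5-dimethoxyphenyl)-6-methyl-4H-pyran-4-one | COc1cc(-c2cc(=O)cc(C)o2)cc(Br)c1OC | intermediate
11 | 2-[3,4-dimethoxy-5-(4,4,5,5-tetramethyl-1,3,2-dioxaborolan-2-yl)phenyl]-6-methyl-4H-pyran-4-one | COc1cc(-c2cc(=O)cc(C)o2)cc(B2OC(C)(C)C(C)(C)O2)c1OC | intermediate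
12 | 5,7-bis(benzyloxy)-2-[4-(benzyloxy)phenyl]-8-[2,3-dimethoxy-5-(6-methyl-4-oxo-4H-pyran-2-yl)phenyl]-4H-chromen-4-one | COc1cc(-c2cc(=O)cc(C)o2)cc(-c2c(OCc3ccccc3)cc(OCc3ccccc3)c3c(=O)cc(-c4ccc(OCc5ccccc5)cc4)oc23)c1OC | intermediate
13 | 2-{6-[3-(5'',7'',4'''-tri-O-benzylapigenin-8''-yl)-4,5-dimethoxyphenyl]-4-oxo-4H-pyran-2-yl}acetic acid | COc1cc(-c2cc(=O)cc(CC(=O)O)o2)cc(-c2c(OCc3ccccc3)cc(OCc3ccccc3)c3c(=O)cc(-c4ccc(OCc5ccccc5)cc4)oc23)c1OC | intermediate
14 | 1-acylimidazole (imidazolide) of acid 13 | COc1cc(-c2cc(=O)cc(CC(=O)n3ccnc3)o2)cc(-c2c(OCc3ccccc3)cc(OCc3ccccc3)c3c(=O)cc(-c4ccc(OCc5ccccc5)cc4)oc23)c1OC | intermediate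
15 | methyl 4-{6-[3-(5'',7'',4'''-tri-O-benzylapigenin-8''-yl)-4,5-dimethoxyphenyl]-4-oxo-4H-pyran-2-yl}-3-oxobutanoate | COc1cc(-c2cc(=O)cc(CC(=O)CC(=O)OC)o2)cc(-c2c(OCc3ccccc3)cc(OCc3ccccc3)c3c(=O)cc(-c4ccc(OCc5ccccc5)cc4)oc23)c1OC | intermediate
16 | 5'',7'',4'''-tri-O-benzyl-5'-methoxybilobetin | COc1cc(-c2cc(=O)c3c(O)cc(O)cc3o2)cc(-c2c(OCc4ccccc4)cc(OCc4ccccc4)c3c(=O)cc(-c4ccc(OCc5ccccc5)cc4)oc23)c1OC | intermediate
17 | 5'-methoxybilobetin | COc1cc(-c2cc(=O)c3c(O)cc(O)cc3o2)cc(-c2c(O)cc(O)c3c(=O)cc(-c4ccc(O)cc4)oc23)c1OC | target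

**Step count**
Total: 12 steps. Longest linear sequence: 9 steps (steps 1–4, then 8–12); the ring B branch (steps 5–7) joins at step 8.

**Steps most likely to fail**

Step 11 (the labelled step). The substrate may rest as the inert magnesium chelate of the enolized keto ester, so that C-acylation at C4a never starts. Alternatively methoxide may open the pyranone and the released polyketide may then fold in aldol modes. The fallback builds ring A of unit 1 from a ready-made phloroglucinol unit by known chemistry; it sets out from acetophenone 2, uses iodoflavone 6 as partner, and comes back at target 17. Compound 2 would be condensed with commercial 3-bromo-4,5-dimethoxybenzaldehyde (KOH, EtOH) to (E)-1-[2,4-bis(benzyloxy)-6-hydroxyphenyl]-3-(3-bromo-4,5-dimethoxyphenyl)prop-2-en-1-one F1. I2 in DMSO at 130 °C should close it to 5,7-bis(benzyloxy)-2-(3-bromo-4,5-dimethoxyphenyl)-4H-chromen-4-one F2. Miyaura borylation (B2pin2, PdCl2(dppf), KOAc) would give the pinacol boronate F3. Suzuki coupling of F3 with 6 (Pd(OAc)2, SPhos, K3PO4) would give the pentabenzyl biflavone F4. BCl3 with pentamethylbenzene would then remove all five benzyl groups to give 17.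

Step 9. Metalation may be incomplete or misdirected among the many CH positions of 12, and the pyranylacetic acid may lose CO2 during acidic isolation. The fallback installs the carboxyl carbon before the biaryl coupling and keeps it masked; it sets out from bromide 10 and comes back at acid 13. Compound 10 would be treated with LiN(SiMe3)2 (2.2 equiv) and Boc2O at −78 °C to give tert-butyl 2-[6-(3-bromo-4,5-dimethoxyphenyl)-4-oxo-4H-pyran-2-yl]acetate F5. Miyaura borylation would give the pinacol boronate F6, and Suzuki coupling with 6 would give the tert-butyl ester of acid 13 F7. CF3CO2H in CH2Cl2 at 0 °C would release 13, which is taken into step 10 at once without heating.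

Step 8. Transmetalation at the doubly ortho-flanked C8'' may be slow, so that protodeboronation of 11 and reductive loss of iodine from 6 take over, or the base may provoke side reactions at the pyranone methyl group. The fallback inverts the order of biaryl coupling and pyranone construction; it sets out from ester 7, uses 6 and 8, and comes back at 12. Compound 7 would be borylated (B2pin2, PdCl2(dppf), KOAc) to methyl 3,4-dimethoxy-5-(4,4,5,5-tetramethyl-1,3,2-dioxaborolan-2-yl)benzoate F8. Coupling with 6 would give methyl 3-(5'',7'',4'''-tri-O-benzylapigenin-8''-yl)-4,5-dimethoxybenzoate F9, a simple benzoate partner of the kind usual in 8-arylflavone couplings. The dianion of 8 (LiN(iPr)2, THF, −78 to −20 °C) should be acylated by the ester of F9 in preference to the deactivated flavone carbonyl, giving 1-[3-(5'',7'',4'''-tri-O-benzylapigenin-8''-yl)-4,5-dimethoxyphenyl]hexane-1,3,5-trione F10. Catalytic p-TsOH in warm toluene would close F10 to 12.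

**Further compounds**
F1 | step 11 | (E)-1-[2,4-bis(benzyloxy)-6-hydroxyphenyl]-3-(3-bromo-4,5-dimethoxyphenyl)prop-2-en-1-one | COc1cc(/C=C/C(=O)c2c(O)cc(OCc3ccccc3)cc2OCc2ccccc2)cc(Br)c1OC
F2 | step 11 | 5,7-bis(benzyloxy)-2-(3-bromo-4,5-dimethoxyphenyl)-4H-chromen-4-one | COc1cc(-c2cc(=O)c3c(OCc4ccccc4)cc(OCc4ccccc4)cc3o2)cc(Br)c1OC
F3 | step 11 | 5,7-bis(benzyloxy)-2-[3,4-dimethoxy-5-(4,4,5,5-tetramethyl-1,3,2-dioxaborolan-2-yl)phenyl]-4H-chromen-4-one | COc1cc(-c2cc(=O)c3c(OCc4ccccc4)cc(OCc4ccccc4)cc3o2)cc(B2OC(C)(C)C(C)(C)O2)c1OC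
F4 | step 11 | 5,7,5'',7'',4'''-penta-O-benzyl-5'-methoxybilobetin | COc1cc(-c2cc(=O)c3c(OCc4ccccc4)cc(OCc4ccccc4)cc3o2)cc(-c2c(OCc3ccccc3)cc(OCc3ccccc3)c3c(=O)cc(-c4ccc(OCc5ccccc5)cc4)oc23)c1OC
F5 | step 9 | tert-butyl 2-[6-(3-bromo-4,5-dimethoxyphenyl)-4-oxo-4H-pyran-2-yl]acetate | COc1cc(-c2cc(=O)cc(CC(=O)OC(C)(C)C)o2)cc(Br)c1OC
F6 | step 9 | tert-butyl 2-{6-[3,4-dimethoxy-5-(4,4,5,5-tetramethyl-1,3,2-dioxaborolan-2-yl)phenyl]-4-oxo-4H-pyran-2-yl}acetate | COc1cc(-c2cc(=O)cc(CC(=O)OC(C)(C)C)o2)cc(B2OC(C)(C)C(C)(C)O2)c1OC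
F7 | step 9 | tert-butyl 2-{6-[3-(5'',7'',4'''-tri-O-benzylapigenin-8''-yl)-4,5-dimethoxyphenyl]-4-oxo-4H-pyran-2-yl}acetate | COc1cc(-c2cc(=O)cc(CC(=O)OC(C)(C)C)o2)cc(-c2c(OCc3ccccc3)cc(OCc3ccccc3)c3c(=O)cc(-c4ccc(OCc5ccccc5)cc4)oc23)c1OC
F8 | step 8 | methyl 3,4-dimethoxy-5-(4,4,5,5-tetramethyl-1,3,2-dioxaborolan-2-yl)benzoate | COC(=O)c1cc(OC)c(OC)c(B2OC(C)(C)C(C)(C)O2)c1
F9 | step 8 | methyl 3-(5'',7'',4'''-tri-O-benzylapigenin-8''-yl)-4,5-dimethoxybenzoate | COC(=O)c1cc(OC)c(OC)c(-c2c(OCc3ccccc3)cc(OCc3ccccc3)c3c(=O)cc(-c4ccc(OCc5ccccc5)cc4)oc23)c1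
F10 | step 8 | 1-[3-(5'',7'',4'''-tri-O-benzylapigenin-8''-yl)-4,5-dimethoxyphenyl]hexane-1,3,5-trione | COc1cc(C(=O)CC(=O)CC(C)=O)cc(-c2c(OCc3ccccc3)cc(OCc3ccccc3)c3c(=O)cc(-c4ccc(OCc5ccccc5)cc4)oc23)c1OC
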